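The numbers in the tables stem from a simulated flask with constants of no real substance; the scatter is artificial.

**The leftover.** Start from what is left in the green flask at its last reading, 6.00 h: 18.5 % of the starting complex stands as complex with one exchanged. You want to know what stands at 10 h.

| flask | starting complex | incoming ligand | protic impurity | remark | time |
|---|---|---|---|---|---|
| green | 0.20 M | 0.20 M | 0.020 M | run made earlier |  |
| red | 0.10 M | 0.20 M | 0.020 M | run made earlier |  |
| ochre | 0.40 M | 0.20 M | 0.020 M | run made earlier |  |
| north-east | 0.20 M | 0.200 M | 0.0200 M | one stirred flow tank at steady state, fed with the mixture as stated, mean residence time 10 h |  |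
| north-west | 0.20 M (fed, over 8.00 h) | 0.200 M | 0.0200 M | all but starting complex at the start; starting complex goes in evenly over 8.00 h, the run ends at 10 h | 10 h |
| south | 0.20 M | 0.200 M (fed, over 8.00 h) | 0.0200 M | all but incoming ligand at the start; incoming ligand goes in evenly over 8.00 h, the run ends at 10 h | 10 h |
| south-east | 0.20 M | 0.200 M | 0.0200 M | everything together in a closed stirred flask, run for 10 h | 10 h |

| run | time / h | complex with one exchanged / % |
|---|---|---|
| green | 0.500 | 17.9 |
| green | 0.833 | 23.1 |
| green | 1.33 | 25.9 |
| green | 2.00 | 27.9 |
| green | 4.00 | 22.0 |
| green | 6.00 | 18.5 |
| red | 0.500 | 18.3 |
| red | 1.50 | 33.3 |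
| red | 3.00 | 31.1 |
| red | 4.00 | 30.4 |
| red | 6.00 | 23.7 |
| red | 8.00 | 21.6 |
| ochre | 1.33 | 19.5 |
| ochre | 2.50 | 19.4 |
| ochre | 4.00 | 16.6 |
| ochre | 5.00 | 14.1 |
| ochre | 6.00 | 12.6 |
| ochre | 8.00 | 13.7 |

(readings scatter by 1 percentage point)

- the set-up with the highest amount of complex with one exchanged at the outlet or at the end, in percent of the starting complex put in ("none" if the first two lie within 2 percentage points) (north-east / north-west / south / south-east / none)
- amount of complex with one exchanged at the outlet or at the end, in percent of the starting complex put in, north-east
- amount of complex with one exchanged at the outlet or at the end, in percent of the starting complex put in, north-west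
- amount of complex with one exchanged at the outlet or at the end, in percent of the starting complex put in, south
- amount of complex with one exchanged at the outlet or at the end, in percent of the starting complex put in, south-east

- the stated concentrations are those of everything mixed, before any reaction; amounts are the same in each set-up
- the numbers in the tables scatter with a standard deviation of 1 percentage point
- the feed brings no volume worth counting
- the earlier runs were made in a closed, stirred flask

**The ledger.** Book the incoming ligand of green, c(incoming ligand) = 0.20 M. First entry: protic impurity, at one ligand each as I assume, 0.020 M. That leaves 0.180 M, less than c(starting complex) = 0.20 M, so on paper the ligand is the limiting reagent. Second entry: complex with one exchanged, 0.0370 M at the last reading. Third entry, the open one: 0.143 M, free ligand or products nobody read. With it the books close.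

**One molecule.** At 2.00 h the second entry held 0.0558 M, so it has been shrinking. Follow one molecule of complex with one exchanged: it stays or it passes on. Green's two readings give 0.103 h⁻¹, the fade rate: the logarithm of the ratio of two readings past the peak, over the hours between them, taken as a pseudo-first-order loss. For a stretch a few hours past the peak I reckon its survival chance as the exponential of minus fade rate times hours; the rate is net of whatever still forms, so this is an estimate.

**My reckoning.** Over the last 4.00 h the chance is 66.3 %, so the closed flask ends near 12.3 %. Red's readings give 0.0729 h⁻¹ over other hours, but with a scatter of 1 percentage point per reading I can't tell that from green's rate. Whatever forms as a feed ends has 2.00 h to survive, a chance of 81.4 %.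

**The forecast.** It names north-west, with 20 % north-east, 26 % north-west, 19 % south and 14 % south-east, a closed flask above mine. Its ground: “Low standing metal concentration should therefore help”.

**The flask.** South comes first: south at 21.0 %, against 17.7 % north-west, 17.3 % north-east and 14.9 % south-east.

    starting complex + incoming ligand ⇌ leaving ligand + complex with one exchanged (K = 0.390, k = 7.20 × 10⁻⁴ M⁻¹ s⁻¹)
    complex with one exchanged + incoming ligand ⇌ leaving ligand + complex with two exchanged (K = 2.30, k = 2.50 × 10⁻⁴ M⁻¹ s⁻¹)
    protic impurity + incoming ligand → quenched reagent (k = 0.00470 M⁻¹ s⁻¹)
    complex with one exchanged + incoming ligand → over-reaction product (k = 1.60 × 10⁻⁴ M⁻¹ s⁻¹)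

In south-east at 10.0 h, complex with one exchanged is made at 0.198 of the rate at which it is used up, each step taken net. Its amount is therefore still falling there. South-east read at 6.0 h holds 19.0 %, and the survival chance takes that to 12.6 %, under its simulated 14.9 %. South holds 23.9 % at 8.00 h, and the chance takes that to 19.5 %, under its simulated 21.0 %.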